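**Retrosynthetic overview** (germacrane numbering)
1. Last disconnection: the 8-O ester, giving the 8α-alcohol (15-O-TBDPS-salonitenolide) and a (3R)-4-acetoxy-3-silyloxy-2-methylidenebutanoic acid made from (S)-glyceraldehyde acetonide via an alkyne and Markovnikov hydroxycarbonylation.
2. Key disconnection C7–C8: a SmI2-generated C8 ketyl radical closes the ten-membered ring by 10-exo addition to C7 of an α-(silyloxymethyl)butenolide; the samarium enolate then expels silanolate to unveil the α-methylene lactone. C7 and C8 are set in this step.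
3. Butenolide (C6 stereocentre): Zn–ProPhenol alkynylation of a Z-enal, hydroxyl-directed trans-hydroalumination/iodination, Pd carbonylative lactonisation.
4. Acyclic chain: Negishi carboalumination of butynol (E-C1=C10), oxirane (C2–C3), copper-catalysed anti-carbomagnesiation of propargyl alcohol (C4=C5 with the C15 oxygen), DMF (C6).
5. Ring order: butenolide first, ten-membered carbocycle second.

Assumption: the SMILES is read as 4′-O-acetylcnicin, 6R,7R,8S,3′R, with both ring alkenes trans within the ring (C6 = lactone O–CH, C8 = ester carbon, C11=C13 = methylene, C12 = lactone C=O, C14 = methyl, C15 = CH2OH).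

**Step 1**
Reactants: 1 but-3-yn-1-ol
Product: 2 (but-3-yn-1-yloxy)triethylsilane
Conditions: TESCl, imidazole, CH2Cl2, 0 °C to rt
Reagents that add atoms: chlorotriethylsilane, CC[Si](Cl)(CC)CC
Why: Standard silyl ether formation; TES is chosen because it can later be oxidised off directly next to TBS and TBDPS ethers.

**Step 2**
Reactants: 2 (but-3-yn-1-yloxy)triethylsilane; 3 oxirane
Product: 6 (3E)-4-methyl-6-(triethylsilyloxy)hex-3-en-1-ol, via alkenylalane 4 (not isolated), via lithium alanate 5 (not isolated)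
Conditions: Me3Al (2 equiv), Cp2ZrCl2 (20 mol%), CH2Cl2, 0 °C to rt; n-BuLi, hexane–THF, −30 °C; then 3, −30 to 0 °C; aq. NH4Cl
Reagents that add atoms: trimethylaluminium, C[Al](C)C
Why: Negishi zirconium-catalysed carboalumination adds CH3 and Al syn with Al on the terminal carbon, which fixes the E trisubstituted C1=C10 alkene, and the derived alanate opens oxirane with retention at the alkenyl carbon to append C2–C3.

**Step 3**
Reactants: 6 (3E)-4-methyl-6-(triethylsilyloxy)hex-3-en-1-ol
Product: 8 [(3E)-6-bromo-3-methylhex-3-en-1-yl]oxy(triethyl)silane, via mesylate 7 (not isolated)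
Conditions: MsCl, Et3N, CH2Cl2, 0 °C; then LiBr, THF, 40 °C
Reagents that add atoms: lithium bromide, [Li+].[Br-]
Why: Mesylation followed by SN2 displacement with bromide (Finkelstein type) under near-neutral conditions that keep the TES ether.

**Step 4**
Reactants: 8 homoallylic bromide; 9 prop-2-yn-1-ol
Product: 13 (2Z)-3-iodo-2-[(3E)-4-methyl-6-(triethylsilyloxy)hex-3-en-1-yl]prop-2-en-1-ol, via Grignard reagent 10 (not isolated), via chloromagnesium propynolate 11 (not isolated), via cyclic alkenylmagnesium alkoxide 12 (not isolated)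
Conditions: 8, Mg, THF, 40 °C; 9 + i-PrMgCl (1.0 equiv), THF, 0 °C; combine, CuI (10 mol%), rt, 16 h; I2, THF, −20 °C
Reagents that add atoms: iodine, [I][I]
Why: Duboudin-type copper-catalysed anti-carbomagnesiation of the propargylic alkoxide puts the alkyl group on the internal carbon and magnesium cis to the CH2O group in a five-membered chelate, so iodinolysis with retention gives the Z iodide that fixes the C4=C5 geometry (C15 cis to the future C6).

**Step 5**
Reactants: 13 (Z)-iodo allylic alcohol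
Product: 14 tert-butyl{[(2Z)-3-iodo-2-[(3E)-4-methyl-6-(triethylsilyloxy)hex-3-en-1-yl]prop-2-en-1-yl]oxy}diphenylsilane
Conditions: TBDPSCl, imidazole, CH2Cl2, rt
Reagents that add atoms: tert-butyl(chloro)diphenylsilane, CC(C)(C)[Si](Cl)(c1ccccc1)c1ccccc1
Why: Standard silylation; the bulky, acid-stable TBDPS group on O-15 resists 1,4-silyl migration in step 6 and stays distinct from the TBS ether introduced in step 7.

**Step 6**
Reactants: 14 (Z)-alkenyl iodide
Product: 16 (2Z,6E)-3-[(tert-butyldiphenylsilyloxy)methyl]-7-methyl-9-(triethylsilyloxy)nona-2,6-dienal, via alkenyllithium 15 (not isolated)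
Conditions: t-BuLi (2.05 equiv), Et2O, −78 °C, 15 min; DMF, −78 to 0 °C; aq. NH4Cl
Reagents that add atoms: N,N-dimethylformamide, CN(C)C=O
Why: Iodine–lithium exchange proceeds with retention of alkene geometry and formylation of the alkenyllithium with DMF (Bouveault type) installs C6 as the Z-enal.

**Step 7**
Reactants: 16 (2Z,6E)-enal; 17 tert-butyldimethyl(prop-2-yn-1-yloxy)silane
Product: 19 (4R,5Z,9E)-1-(tert-butyldimethylsilyloxy)-6-[(tert-butyldiphenylsilyloxy)methyl]-10-methyl-12-(triethylsilyloxy)dodeca-5,9-dien-2-yn-4-ol, via alkynylzinc 18 (not isolated)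
Conditions: 17 (3 equiv), Me2Zn (3 equiv), (S,S)-ProPhenol [2,6-bis{[(S)-2-(hydroxydiphenylmethyl)pyrrolidin-1-yl]methyl}-4-methylphenol] (20 mol%), Ph3P=O (40 mol%), toluene, 4 °C, 48 h
Reagents that add atoms: none
Why: Dinuclear zinc–ProPhenol catalysed enantioselective alkynylation of an α,β-unsaturated aldehyde; with the (S,S) ligand the alkynylzinc is expected to attack the Si face (the facial sense of ProPhenol alkyne additions), giving the 4R carbinol that becomes C6 (the ligand antipode would give 4S).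

**Step 8**
Reactants: 19 (4R)-propargylic alcohol
Product: 21 (2Z,4R,5Z,9E)-1-(tert-butyldimethylsilyloxy)-6-[(tert-butyldiphenylsilyloxy)methyl]-2-iodo-10-methyl-12-(triethylsilyloxy)dodeca-2,5,9-trien-4-ol, via cyclic alkenylalanate 20 (not isolated)
Conditions: NaAlH2(OCH2CH2OMe)2 (1.6 equiv), THF, 0 °C, 2 h; I2, THF, −78 °C
Reagents that add atoms: iodine, [I][I]
Why: Hydroxyl-directed trans-hydroalumination of the propargylic alcohol delivers hydride to the proximal carbon and aluminium to the distal one in a five-membered alanate, and iodinolysis with retention gives the iodide cis to the carbinol; the silylated propargylic oxygen does not direct and at 0 °C does not eliminate to an allene.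

**Step 9**
Reactants: 21 (Z)-iodo dienol
Product: 22 (5R)-3-[(tert-butyldimethylsilyloxy)methyl]-5-[(1Z,5E)-2-[(tert-butyldiphenylsilyloxy)methyl]-6-methyl-8-(triethylsilyloxy)octa-1,5-dien-1-yl]furan-2(5H)-one
Conditions: PdCl2(PPh3)2 (5 mol%), CO (1 atm), K2CO3, THF, 40 °C
Reagents that add atoms: carbon monoxide, [C-]#[O+]
Why: Palladium-catalysed carbonylative lactonisation (oxidative addition of zerovalent palladium into C–I, CO insertion, capture of the acylpalladium by the cis hydroxyl) closes the butenolide without touching the C6 stereocentre.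

**Step 10**
Reactants: 22 butenolide TES ether
Product: 23 (3E,7Z)-8-[(2R)-4-[(tert-butyldimethylsilyloxy)methyl]-5-oxo-2,5-dihydrofuran-2-yl]-7-[(tert-butyldiphenylsilyloxy)methyl]-3-methylocta-3,7-dienal
Conditions: IBX (3 equiv), DMSO, rt
Reagents that add atoms: none
Why: IBX in DMSO cleaves the primary TES ether and oxidises the freed alcohol in one pot (oxidative desilylation) while TBS and TBDPS ethers survive, and the neutral medium keeps the β,γ-unsaturated aldehyde from conjugating.

**Step 11**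
Reactants: 23 aldehyde butenolide
Product: 26 (3aR,4S,6E,10Z,11aR)-10-[(tert-butyldiphenylsilyloxy)methyl]-4-hydroxy-6-methyl-3-methylidene-3a,4,5,8,9,11a-hexahydrocyclodeca[b]furan-2(3H)-one, via ketyl radical 24 (not isolated), via samarium enolate 25 (not isolated)
Conditions: 23 added over 6 h to SmI2 (2.5 equiv, 0.01 M in THF), 0 °C, no proton source; 30 min; aq. NH4Cl
Reagents that add atoms: none
Why: Proposed new method: SmI2 reduces the aldehyde to a samarium ketyl radical that adds 10-exo-trig to C7 of the butenolide (a ketyl–enoate coupling of the Fukuzawa type, known for five- to eight-membered rings and here stretched to a ten-membered ring by high dilution and by chelation of trivalent samarium between the ketyl oxygen and the lactone carbonyl); the resulting α-lactone radical is reduced by a second SmI2 to the samarium enolate, which expels tert-butyldimethylsilanolate (E1cB, as in SmI2-induced β-eliminations of β-oxygenated samarium enolates) to give the exocyclic methylene; C7 is attacked anti to the C6–C5 bond (trans lactone, the low-strain fusion for an E,E-cyclodecadiene) and the bulky O–Sm group takes the pseudo-equatorial site anti to C6 with H7/H8 antiperiplanar, which corresponds to 8S.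

**Step 12**
Reactants: 27 (4S)-2,2-dimethyl-1,3-dioxolane-4-carbaldehyde
Product: 28 (4R)-4-ethynyl-2,2-dimethyl-1,3-dioxolane
Conditions: dimethyl (1-diazo-2-oxopropyl)phosphonate, K2CO3, MeOH, 0 °C to rt
Reagents that add atoms: dimethyl (1-diazo-2-oxopropyl)phosphonate, CC(=O)C(=[N+]=[N-])P(=O)(OC)OC
Why: Ohira–Bestmann homologation (Seyferth–Gilbert type) converts the aldehyde into the terminal alkyne with the α-stereocentre retained (the descriptor changes from S to R only through the priority change).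

**Step 13**
Reactants: 28 (4R)-alkyne acetonide
Product: 29 (2R)-but-3-yne-1,2-diol
Conditions: AcOH–H2O 4:1, 40 °C
Reagents that add atoms: none
Why: Acid-catalysed acetonide hydrolysis; the stereocentre is not involved.

**Step 14**
Reactants: 29 (2R)-but-3-yne-1,2-diol
Product: 30 (2R)-2-hydroxybut-3-yn-1-yl acetate
Conditions: AcCl (1.05 equiv), 2,4,6-collidine, CH2Cl2, −78 °C
Reagents that add atoms: acetyl chloride, CC(Cl)=O
Why: Low-temperature acylation with a hindered pyridine base is selective for the primary hydroxyl.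

**Step 15**
Reactants: 30 (2R)-2-hydroxybut-3-yn-1-yl acetate
Product: 31 (2R)-2-(tert-butyldimethylsilyloxy)but-3-yn-1-yl acetate
Conditions: TBSOTf, 2,6-lutidine, CH2Cl2, −78 °C
Reagents that add atoms: tert-butyldimethylsilyl trifluoromethanesulfonate, CC(C)(C)[Si](C)(C)OS(=O)(=O)C(F)(F)F
Why: Silylation of the secondary propargylic alcohol under cold, weakly basic conditions avoids acetyl migration.

**Step 16**
Reactants: 31 (2R)-silyloxy alkyne acetate
Product: 32 (3R)-4-acetoxy-3-(tert-butyldimethylsilyloxy)-2-methylidenebutanoic acid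
Conditions: Pd(OAc)2 (2 mol%), 2-(diphenylphosphino)pyridine (10 mol%), TsOH (5 mol%), CO (20 bar), H2O (5 equiv), THF, 50 °C
Reagents that add atoms: carbon monoxide, [C-]#[O+]; water, O
Why: Palladium hydride catalysed Markovnikov hydroxycarbonylation of a terminal alkyne (Drent-type pyridylphosphine catalyst) gives the 2-substituted acrylic acid, with the excess basic ligand buffering the acid so that the silyl ether and acetate survive; the stereocentre is untouched.

**Step 17**
Reactants: 26 macrocyclic 8α-alcohol; 32 (3R)-acid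
Product: 34 [(3aR,4S,6E,10Z,11aR)-10-[(tert-butyldiphenylsilyloxy)methyl]-6-methyl-3-methylidene-2-oxo-2,3,3a,4,5,8,9,11a-octahydrocyclodeca[b]furan-4-yl] (3R)-4-acetoxy-3-(tert-butyldimethylsilyloxy)-2-methylidenebutanoate, via mixed anhydride 33 (not isolated)
Conditions: 32, 2,4,6-trichlorobenzoyl chloride, Et3N, toluene, rt; then 26, DMAP (0.5 equiv), 0 °C to rt
Reagents that add atoms: none
Why: Yamaguchi esterification acylates the hindered secondary 8-hydroxyl through the mixed anhydride with retention at C8 and C3′.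

**Step 18**
Reactants: 34 bis-silyl ester
Product: 35 [(3aR,4S,6E,10Z,11aR)-10-(hydroxymethyl)-6-methyl-3-methylidene-2-oxo-2,3,3a,4,5,8,9,11a-octahydrocyclodeca[b]furan-4-yl] (3R)-4-acetoxy-3-hydroxy-2-methylidenebutanoate (4′-O-acetylcnicin)
Conditions: HF·pyridine, pyridine, THF, 0 °C to rt
Reagents that add atoms: none
Why: Buffered fluoride desilylation removes the TBDPS and TBS ethers while sparing the acetate (no acyl migration), both acrylate units and the acid-sensitive 1(10),4-diene.

**Compound list**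
1 | but-3-yn-1-ol | C#CCCO | starting material
2 | (but-3-yn-1-yloxy)triethylsilane | C#CCCO[Si](CC)(CC)CC | intermediate
3 | oxirane | C1CO1 | starting material
4 | [(1E)-2-methyl-4-(triethylsilyloxy)but-1-en-1-yl]dimethylalane | C[Al](C)/C=C(\C)CCO[Si](CC)(CC)CC | intermediate
5 | lithium butyl(dimethyl)[(1E)-2-methyl-4-(triethylsilyloxy)but-1-en-1-yl]aluminate | [Li+].CCCC[Al-](C)(C)/C=C(\C)CCO[Si](CC)(CC)CC | intermediate
6 | (3E)-4-methyl-6-(triethylsilyloxy)hex-3-en-1-ol | OCC/C=C(\C)CCO[Si](CC)(CC)CC | intermediate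
7 | (3E)-4-methyl-6-(triethylsilyloxy)hex-3-en-1-yl methanesulfonate | CS(=O)(=O)OCC/C=C(\C)CCO[Si](CC)(CC)CC | intermediate
8 | [(3E)-6-bromo-3-methylhex-3-en-1-yl]oxy(triethyl)silane | BrCC/C=C(\C)CCO[Si](CC)(CC)CC | intermediate
9 | prop-2-yn-1-ol | C#CCO | starting material
10 | bromo[(3E)-4-methyl-6-(triethylsilyloxy)hex-3-en-1-yl]magnesium | Br[Mg]CC/C=C(\C)CCO[Si](CC)(CC)CC | intermediate
11 | chloro(prop-2-yn-1-yloxy)magnesium | C#CCO[Mg]Cl | intermediate
12 | 4-[(3E)-4-methyl-6-(triethylsilyloxy)hex-3-en-1-yl]-2,5-dihydro-1,2-oxamagnesole | [Mg]1OCC(CC/C=C(\C)CCO[Si](CC)(CC)CC)=C1 | intermediate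
13 | (2Z)-3-iodo-2-[(3E)-4-methyl-6-(triethylsilyloxy)hex-3-en-1-yl]prop-2-en-1-ol | I/C=C(\CO)CC/C=C(\C)CCO[Si](CC)(CC)CC | intermediate
14 | tert-butyl{[(2Z)-3-iodo-2-[(3E)-4-methyl-6-(triethylsilyloxy)hex-3-en-1-yl]prop-2-en-1-yl]oxy}diphenylsilane | I/C=C(\CO[Si](c1ccccc1)(c1ccccc1)C(C)(C)C)CC/C=C(\C)CCO[Si](CC)(CC)CC | intermediate
15 | [(1Z,5E)-2-[(tert-butyldiphenylsilyloxy)methyl]-6-methyl-8-(triethylsilyloxy)octa-1,5-dien-1-yl]lithium | [Li]/C=C(\CO[Si](c1ccccc1)(c1ccccc1)C(C)(C)C)CC/C=C(\C)CCO[Si](CC)(CC)CC | intermediate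
16 | (2Z,6E)-3-[(tert-butyldiphenylsilyloxy)methyl]-7-methyl-9-(triethylsilyloxy)nona-2,6-dienal | O=C/C=C(\CO[Si](c1ccccc1)(c1ccccc1)C(C)(C)C)CC/C=C(\C)CCO[Si](CC)(CC)CC | intermediate
17 | tert-butyldimethyl(prop-2-yn-1-yloxy)silane | C#CCO[Si](C)(C)C(C)(C)C | starting material
18 | [3-(tert-butyldimethylsilyloxy)prop-1-yn-1-yl](methyl)zinc | C[Zn]C#CCO[Si](C)(C)C(C)(C)C | intermediate
19 | (4R,5Z,9E)-1-(tert-butyldimethylsilyloxy)-6-[(tert-butyldiphenylsilyloxy)methyl]-10-methyl-12-(triethylsilyloxy)dodeca-5,9-dien-2-yn-4-ol | CC(C)(C)[Si](C)(C)OCC#C[C@H](O)/C=C(\CO[Si](c1ccccc1)(c1ccccc1)C(C)(C)C)CC/C=C(\C)CCO[Si](CC)(CC)CC | intermediate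
20 | sodium 2,2-bis(2-methoxyethoxy)-2,5-dihydro-1,2-oxaluminol-2-uide carrying CH2OTBS at C3 and the dienyl chain at C5 (cyclic alkenylalanate of 19) | [Na+].COCCO[Al-]1(OCCOC)O[C@H](/C=C(\CO[Si](c2ccccc2)(c2ccccc2)C(C)(C)C)CC/C=C(\C)CCO[Si](CC)(CC)CC)C=C1CO[Si](C)(C)C(C)(C)C | intermediate
21 | (2Z,4R,5Z,9E)-1-(tert-butyldimethylsilyloxy)-6-[(tert-butyldiphenylsilyloxy)methyl]-2-iodo-10-methyl-12-(triethylsilyloxy)dodeca-2,5,9-trien-4-ol | CC(C)(C)[Si](C)(C)OC/C(I)=C/[C@H](O)/C=C(\CO[Si](c1ccccc1)(c1ccccc1)C(C)(C)C)CC/C=C(\C)CCO[Si](CC)(CC)CC | intermediate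
22 | (5R)-3-[(tert-butyldimethylsilyloxy)methyl]-5-[(1Z,5E)-2-[(tert-butyldiphenylsilyloxy)methyl]-6-methyl-8-(triethylsilyloxy)octa-1,5-dien-1-yl]furan-2(5H)-one | O=C1O[C@H](/C=C(\CO[Si](c2ccccc2)(c2ccccc2)C(C)(C)C)CC/C=C(\C)CCO[Si](CC)(CC)CC)C=C1CO[Si](C)(C)C(C)(C)C | intermediate
23 | (3E,7Z)-8-[(2R)-4-[(tert-butyldimethylsilyloxy)methyl]-5-oxo-2,5-dihydrofuran-2-yl]-7-[(tert-butyldiphenylsilyloxy)methyl]-3-methylocta-3,7-dienal | O=C1O[C@H](/C=C(\CO[Si](c2ccccc2)(c2ccccc2)C(C)(C)C)CC/C=C(\C)CC=O)C=C1CO[Si](C)(C)C(C)(C)C | intermediate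
24 | samarium ketyl radical of 23 (O-bound SmI2, radical at C8) | O=C1O[C@H](/C=C(\CO[Si](c2ccccc2)(c2ccccc2)C(C)(C)C)CC/C=C(\C)C[CH]O[Sm](I)I)C=C1CO[Si](C)(C)C(C)(C)C | intermediate
25 | cyclised bis(diiodosamarium) species: lactone enolate bearing CH2OTBS at C11 and the 8-alkoxide | CC(C)(C)[Si](C)(C)OCC1=C(O[Sm](I)I)O[C@@H]2/C=C(\CO[Si](c3ccccc3)(c3ccccc3)C(C)(C)C)CC/C=C(\C)C[C@H](O[Sm](I)I)[C@@H]12 | intermediate
26 | (3aR,4S,6E,10Z,11aR)-10-[(tert-butyldiphenylsilyloxy)methyl]-4-hydroxy-6-methyl-3-methylidene-3a,4,5,8,9,11a-hexahydrocyclodeca[b]furan-2(3H)-one | C=C1C(=O)O[C@@H]2/C=C(\CO[Si](c3ccccc3)(c3ccccc3)C(C)(C)C)CC/C=C(\C)C[C@H](O)[C@@H]12 | intermediate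
27 | (4S)-2,2-dimethyl-1,3-dioxolane-4-carbaldehyde | O=C[C@@H]1COC(C)(C)O1 | starting material
28 | (4R)-4-ethynyl-2,2-dimethyl-1,3-dioxolane | C#C[C@@H]1COC(C)(C)O1 | intermediate
29 | (2R)-but-3-yne-1,2-diol | C#C[C@@H](O)CO | intermediate
30 | (2R)-2-hydroxybut-3-yn-1-yl acetate | C#C[C@@H](O)COC(C)=O | intermediate
31 | (2R)-2-(tert-butyldimethylsilyloxy)but-3-yn-1-yl acetate | C#C[C@@H](O[Si](C)(C)C(C)(C)C)COC(C)=O | intermediate
32 | (3R)-4-acetoxy-3-(tert-butyldimethylsilyloxy)-2-methylidenebutanoic acid | C=C(C(=O)O)[C@@H](O[Si](C)(C)C(C)(C)C)COC(C)=O | intermediate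
33 | (3R)-4-acetoxy-3-(tert-butyldimethylsilyloxy)-2-methylidenebutanoic 2,4,6-trichlorobenzoic anhydride | C=C(C(=O)OC(=O)c1c(Cl)cc(Cl)cc1Cl)[C@@H](O[Si](C)(C)C(C)(C)C)COC(C)=O | intermediate
34 | [(3aR,4S,6E,10Z,11aR)-10-[(tert-butyldiphenylsilyloxy)methyl]-6-methyl-3-methylidene-2-oxo-2,3,3a,4,5,8,9,11a-octahydrocyclodeca[b]furan-4-yl] (3R)-4-acetoxy-3-(tert-butyldimethylsilyloxy)-2-methylidenebutanoate | C=C1C(=O)O[C@@H]2/C=C(\CO[Si](c3ccccc3)(c3ccccc3)C(C)(C)C)CC/C=C(\C)C[C@H](OC(=O)C(=C)[C@@H](O[Si](C)(C)C(C)(C)C)COC(C)=O)[C@@H]12 | intermediate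
35 | [(3aR,4S,6E,10Z,11aR)-10-(hydroxymethyl)-6-methyl-3-methylidene-2-oxo-2,3,3a,4,5,8,9,11a-octahydrocyclodeca[b]furan-4-yl] (3R)-4-acetoxy-3-hydroxy-2-methylidenebutanoate | C=C1C(=O)O[C@@H]2/C=C(\CO)CC/C=C(\C)C[C@H](OC(=O)C(=C)[C@@H](O)COC(C)=O)[C@@H]12 | target

**Step count**
Total: 18 steps. Longest linear sequence: 13 steps (steps 1–11, 17, 18); steps 12–16 make the side-chain acid.

**Steps most likely to fail**

Step 11 (ring closure). A ten-membered radical closure can lose to simple reduction or pinacol coupling, the enolate may be protonated instead of eliminating, the 8-epimer may form, and the samarium 8-alkoxide may translactonise. Fallback, setting out from 23 and coming back at 26: buffered HF·pyridine (THF, 0 °C) removes only the primary TBS ether of 23 and leaves the TBDPS ether, giving the hydroxymethyl butenolide aldehyde F1. NBS/Me2S (CH2Cl2, −20 °C, Corey–Kim bromination) converts it into the allylic bromide F2. Slow addition of F2 to CrCl2 (THF, 2 mM) closes the ring by a polar intramolecular Nozaki–Hiyama allylation in which the allylchromium reacts through C7 (SE2′), forming C7–C8 and the exocyclic methylene to give 26.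

Step 7 (asymmetric alkynylation). The β,β-disubstituted Z-enal is hindered and may isomerise, and both the level and the sense of induction rest on analogy. Fallback, setting out from 14 and coming back at 19 (16 is bypassed): 17 is deprotonated with n-BuLi and acylated with N-methoxy-N-methylcarbamoyl chloride to give the Weinreb ynamide F3. The alkenyllithium from 14 (t-BuLi, Et2O, −78 °C) adds to F3 to give the cross-conjugated ynone F4. Reduction with (R)-Me-CBS oxazaborolidine [(R)-1-methyl-3,3-diphenylhexahydropyrrolo[1,2-c][1,3,2]oxazaborole] and catecholborane (toluene, −78 °C), with the Z-alkenyl group as the large substituent, gives 19.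

Step 17 (esterification). The 8α-hydroxyl is hindered, the acid is α-branched, and base can move the lactone from O-6 to O-8. Fallback, setting out from 23 and 32 and coming back at 34 (isolated 26 is bypassed): 32 is converted with 1-chloro-N,N,2-trimethylprop-1-en-1-amine under neutral conditions into the acid chloride F5. The ring closure of step 11 is then run without aqueous quench and F5 is added at −78 °C once 23 is consumed, so that the samarium 8-alkoxide is acylated in the flask and gives 34 directly.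

**Further compounds**
F1 | step 11 | (3E,7Z)-7-[(tert-butyldiphenylsilyloxy)methyl]-8-[(2R)-4-(hydroxymethyl)-5-oxo-2,5-dihydrofuran-2-yl]-3-methylocta-3,7-dienal | O=C1O[C@H](/C=C(\CO[Si](c2ccccc2)(c2ccccc2)C(C)(C)C)CC/C=C(\C)CC=O)C=C1CO
F2 | step 11 | (3E,7Z)-8-[(2R)-4-(bromomethyl)-5-oxo-2,5-dihydrofuran-2-yl]-7-[(tert-butyldiphenylsilyloxy)methyl]-3-methylocta-3,7-dienal | O=C1O[C@H](/C=C(\CO[Si](c2ccccc2)(c2ccccc2)C(C)(C)C)CC/C=C(\C)CC=O)C=C1CBr
F3 | step 7 | 4-(tert-butyldimethylsilyloxy)-N-methoxy-N-methylbut-2-ynamide | CON(C)C(=O)C#CCO[Si](C)(C)C(C)(C)C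
F4 | step 7 | (5Z,9E)-1-(tert-butyldimethylsilyloxy)-6-[(tert-butyldiphenylsilyloxy)methyl]-10-methyl-12-(triethylsilyloxy)dodeca-5,9-dien-2-yn-4-one | CC(C)(C)[Si](C)(C)OCC#CC(=O)/C=C(\CO[Si](c1ccccc1)(c1ccccc1)C(C)(C)C)CC/C=C(\C)CCO[Si](CC)(CC)CC
F5 | step 17 | (3R)-4-acetoxy-3-(tert-butyldimethylsilyloxy)-2-methylidenebutanoyl chloride | C=C(C(Cl)=O)[C@@H](O[Si](C)(C)C(C)(C)C)COC(C)=O
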